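**Plan**

1. Core numbering: C1 (prenyl bridgehead), C2–C3–C4 (enolised β-diketone, aroyl on C3), C5 (lavandulyl bridgehead), C6, C7 (prenyl), C8 (CMe2), C9 (bridging C=O); ring A = C1–C2–C3–C4–C5–C9, ring B = C1–C8–C7–C6–C5–C9.
2. Retrosynthetic cuts, in order: O–CH3 at C4 and O–Si; C1–prenyl and C3–aroyl; the C7 chain back to a C7 ketone and then a C7 carbinol; C2=O; ring B at C1–C8 (together with a helper C7–O–C9 bridge); C5–C6 and C5–CH2(lavandulyl) back to 1,5-dimethoxycyclohexa-1,4-diene.
3. Forward: ring A (and the aryl ring) are bought. The doubly allylic carbon of the diene (C5) is alkylated with (R)-lavandulyl iodide, then with an (R)-epoxyprenyl bromide. Ring B is the last ring, closed by the C1–C8 bond.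
4. Enabling feature: C6–C7–C8 with the two methyls on C8 is a prenyl unit hanging from C5, and C5 sits between two oxygenated carbons (C4, C9) whose enol-ether carbons C3 and C1 are equivalent until ring B forms. A 2,3-epoxyprenyl group on C5 can therefore be opened at C8 by C1, and the epoxide centre alone chooses C1 over C3 and sets both bridgeheads.
5. Stereochemistry: the side-chain centre comes from an Evans alkylation (→ (R)-lavandulol). C1/C5 come from the Sharpless-derived epoxide through a chair transition state. The C7 carbinol is a helper that is oxidised away; C7 is then reset by exo-face hydride addition to an exocyclic enal, which gives the 7-endo chain.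

Key step: step 11

Remark: Lav = (2S)-5-methyl-2-(prop-1-en-2-yl)hex-4-en-1-yl; exo = the face of ring B turned away from C3; diene 14 is taken as a purchasable compound (it is the Birch reduction product of 1,3-dimethoxybenzene).

Step 1
Reactants: 1 (R)-4-benzyl-1,3-oxazolidin-2-one; 2 senecioyl chloride (3-methylbut-2-enoyl chloride)
Product: 3 N-senecioyl oxazolidinone (R)-4-benzyl-3-(3-methylbut-2-enoyl)-1,3-oxazolidin-2-one
Conditions: n-BuLi, THF, −78 °C; then 2, −78 to 0 °C
Reagents that add atoms: none
Why: N-acylation of the lithiated oxazolidinone by an acid chloride (attachment of the Evans auxiliary); no stereocentre is formed.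

Step 2
Reactants: 3 N-senecioyl oxazolidinone; 4 prenyl bromide (1-bromo-3-methylbut-2-ene)
Product: 5 alkylated imide (R)-4-benzyl-3-[(2R)-5-methyl-2-(prop-1-en-2-yl)hex-4-enoyl]-1,3-oxazolidin-2-one
Conditions: NaHMDS, THF, −78 °C; then 4, −78 to −40 °C
Reagents that add atoms: none
Why: Evans alkylation of the chelated sodium dienolate, which should react at the α-carbon (deconjugative alkylation) on the face opposite the benzyl group and so set the (2R) centre that becomes the side-chain stereocentre of 29.

Step 3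
Reactants: 5 alkylated imide
Product: 6 (R)-lavandulol [(2R)-5-methyl-2-(prop-1-en-2-yl)hex-4-en-1-ol]
Conditions: LiBH4, Et2O, H2O (1 equiv), 0 °C
Reagents that add atoms: none
Why: reductive cleavage of the N-acyl oxazolidinone to the primary alcohol under non-enolising conditions, so the allylic stereocentre should be kept and the auxiliary recovered.

Step 4
Reactants: 6 (R)-lavandulol
Product: 7 (R)-lavandulyl iodide [(3R)-3-(iodomethyl)-2,6-dimethylhepta-1,5-diene]
Conditions: PPh3, I2, imidazole, CH2Cl2, 0 °C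
Reagents that add atoms: iodine, II
Why: Appel-type iodination of a primary alcohol by SN2 at CH2; the stereocentre is not touched.

Step 5
Reactants: 8 prenol (3-methylbut-2-en-1-ol)
Product: 9 epoxy alcohol [(2S)-3,3-dimethyloxiran-2-yl]methanol
Conditions: Ti(OiPr)4 (cat.), L-(+)-diethyl tartrate (cat.), t-BuOOH, 4 Å MS, CH2Cl2, −20 °C
Reagents that add atoms: tert-butyl hydroperoxide, CC(C)(C)OO
Why: Sharpless asymmetric epoxidation of an allylic alcohol; the L-(+)-tartrate–titanium complex should deliver oxygen to the enantioface that gives the (2S) epoxide.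

Step 6
Reactants: 9 epoxy alcohol
Product: 10 epoxy bromide (2R)-2-(bromomethyl)-3,3-dimethyloxirane
Conditions: PPh3, CBr4, CH2Cl2, 0 °C
Reagents that add atoms: carbon tetrabromide, BrC(Br)(Br)Br
Why: Appel bromination of the primary alcohol; the epoxide carbon is not touched (its descriptor changes from S to R only because CH2Br outranks the ring carbon).

Step 7
Reactants: 11 vanillic acid (4-hydroxy-3-methoxybenzoic acid)
Product: 12 bis-silyl vanillate tert-butyldimethylsilyl 4-[(tert-butyldimethylsilyl)oxy]-3-methoxybenzoate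
Conditions: TBSCl (2.5 equiv), imidazole, DMF, rt
Reagents that add atoms: tert-butyl(chloro)dimethylsilane, CC(C)(C)[Si](C)(C)Cl
Why: silylation of both the phenol and the carboxylic acid (silyl ether and silyl ester formation).

Step 8
Reactants: 12 bis-silyl vanillate
Product: 13 acid chloride 4-[(tert-butyldimethylsilyl)oxy]-3-methoxybenzoyl chloride
Conditions: (COCl)2, DMF (cat.), CH2Cl2, 0 °C to rt
Reagents that add atoms: oxalyl chloride, ClC(=O)C(=O)Cl
Why: Vilsmeier-type conversion of a silyl ester directly into the acid chloride under neutral conditions, which should leave the aryl silyl ether in place.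

Step 9
Reactants: 14 Birch diene 1,5-dimethoxycyclohexa-1,4-diene; 7 (R)-lavandulyl iodide
Product: 15 monoalkylated diene 6-Lav-1,5-dimethoxycyclohexa-1,4-diene
Conditions: t-BuLi, THF, HMPA, −78 °C; then 7, −78 to −20 °C
Reagents that add atoms: none
Why: deprotonation of the CH2 between the two enol ethers gives a cyclohexadienyl anion that is alkylated at its central carbon by SN2 (the carbanion equivalent of C-2 alkylation of cyclohexane-1,3-dione); no new stereocentre arises.

Step 10
Reactants: 15 monoalkylated diene; 10 epoxy bromide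
Product: 16 dialkylated diene 6-{[(2S)-3,3-dimethyloxiran-2-yl]methyl}-6-Lav-1,5-dimethoxycyclohexa-1,4-diene
Conditions: t-BuLi, THF, −78 °C; then 10, −78 to −30 °C
Reagents that add atoms: none
Why: second SN2 alkylation of the cyclohexadienyl anion at the same carbon, attacking the primary CH2–Br next to the epoxide; the new quaternary carbon is not a stereocentre because the two enol-ether arms of the ring are identical, and the epoxide carbon is not touched.

Step 11
Reactants: 16 dialkylated diene
Product: 18 tricyclic ketal (7S)-7,9-epoxy-4,9-dimethoxy-8,8-dimethyl-5-Lav-bicyclo[3.3.1]non-3-ene (bridgeheads as in 29; O7 exo), via C9 methyl oxocarbenium triflate 17 (not isolated)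
Conditions: Me3SiOTf (0.3 equiv), 2,6-lutidine (0.5 equiv), CH2Cl2, −78 °C
Reagents that add atoms: none
Why: Me3SiOTf activates the epoxide and the enol-ether carbon C1 opens it at the tertiary carbon C8 with inversion; the C9 methyl oxocarbenium ion 17 so formed is trapped by the C7 silyloxy oxygen with loss of Me3Si+ (which turns over) to give the ketal. The closest known reaction type is the Lewis acid-mediated epoxide-initiated cation–olefin cyclisation of enol ethers and polyenes, including its use on 6,6-disubstituted 1,5-dimethoxycyclohexa-1,4-dienes. Ring B closes by 6-endo opening of the epoxide (6-enolendo with respect to C1=C9) through a chair; the helper oxolane ring then closes by 5-exo attack of O7 on C9 after ring B flips to a boat. The anti opening forces the C7–O bond into the equatorial (exo) position of that chair, so the (7S) epoxide centre decides which of the two diastereotopic enol ethers reacts (C1 rather than C3) and thereby sets C1 and C5 (C5 becomes a stereocentre only now) as in 29; C9 follows from the geometry of the bridge. Needed are this group selectivity, opening at C8 rather than 5-exo at C7, and C- rather than O-alkylation: they should be secured by the chair/equatorial preference, by the tertiary cation character of C8 together with the strain of the alternative bicyclo[3.2.1] ring, and by the fact that both ring oxygens are methyl ethers; the lavandulyl alkenes are weaker nucleophiles and cannot reach C8 through a common ring size.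

Step 12
Reactants: 18 tricyclic ketal
Product: 19 ketal enone (7S)-7,9-epoxy-4,9-dimethoxy-8,8-dimethyl-5-Lav-bicyclo[3.3.1]non-3-en-2-one
Conditions: PhI(OAc)2, t-BuOOH, K2CO3, EtOAc, −20 °C
Reagents that add atoms: tert-butyl hydroperoxide, CC(C)(C)OO
Why: allylic C–H oxidation by a peroxyl radical chain; C2H2 is the only methylene allylic to the electron-rich enol ether and should be oxidised to the β-methoxy enone, with no stereocentre affected.

Step 13
Reactants: 19 ketal enone
Product: 20 hydroxy dione (7S)-7-hydroxy-4-methoxy-8,8-dimethyl-5-Lav-bicyclo[3.3.1]non-3-ene-2,9-dione (OH exo)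
Conditions: 0.5 M HCl, THF, 0 °C to rt
Reagents that add atoms: water, O
Why: acid hydrolysis of the mixed ketal, which should open at the bridging oxygen (the oxocarbenium ion on the other side would sit at a bridgehead) and release the C9 ketone and the C7 alcohol while the less reactive vinylogous ester survives; C7 is not touched.

Step 14
Reactants: 20 hydroxy dione
Product: 21 trione 4-methoxy-8,8-dimethyl-5-Lav-bicyclo[3.3.1]non-3-ene-2,7,9-trione
Conditions: Dess–Martin periodinane, CH2Cl2, rt
Reagents that add atoms: none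
Why: Dess–Martin oxidation of the secondary alcohol; the helper stereocentre at C7 is erased on purpose after it has set C1 and C5.

Step 15
Reactants: 21 trione
Product: 23 enal (E)-2-(4-methoxy-8,8-dimethyl-2,9-dioxo-5-Lav-bicyclo[3.3.1]non-3-en-7-ylidene)acetaldehyde, via unsaturated N-tert-butyl aldimine 22 (not isolated)
Conditions: Me3SiCH2CH=N-t-Bu, LDA, THF, −78 °C; then 21, −78 to 0 °C; then aq. oxalic acid, rt
Reagents that add atoms: N-tert-butyl-2-(trimethylsilyl)ethan-1-imine, C[Si](C)(C)CC=NC(C)(C)C; water, O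
Why: Peterson-type formyl olefination; the α-silyl aza-enolate should add to the C7 ketone (the C9 ketone lies between two bridgeheads and the enone carbonyl is deactivated), eliminate silanolate and give the enal on hydrolysis; the alkene geometry is of no consequence.

Step 16
Reactants: 23 enal
Product: 25 aldehyde 2-(4-methoxy-8,8-dimethyl-2,9-dioxo-5-Lav-bicyclo[3.3.1]non-3-en-7-yl)acetaldehyde (chain endo), via dimethylphenylsilyl enol ether 24 (not isolated)
Conditions: [(Ph3P)CuH]6 (cat.), PhMe2SiH, toluene, 0 °C to rt; then 0.5 M HCl, THF, 0 °C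
Reagents that add atoms: none
Why: copper hydride-catalysed conjugate reduction (1,4-hydrosilylation) of the enal; hydride should add to C7 from the open exo face, since the endo face is covered by ring A, which places the two-carbon chain endo as required for 29.

Step 17
Reactants: 25 aldehyde
Product: 26 C7-prenyl enone 4-methoxy-8,8-dimethyl-7-(3-methylbut-2-en-1-yl)-5-Lav-bicyclo[3.3.1]non-3-ene-2,9-dione (7R; prenyl endo)
Conditions: i-PrPPh3I, n-BuLi, THF, 0 °C; then 25, −78 °C to rt
Reagents that add atoms: isopropyltriphenylphosphonium iodide, CC(C)[P+](c1ccccc1)(c1ccccc1)c1ccccc1.[I-]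
Why: Wittig olefination with a non-stabilised ylide, which should react with the aldehyde only (the C9 ketone is hindered and the enone unreactive); C7 is not touched.

Step 18
Reactants: 26 C7-prenyl enone; 13 acid chloride
Product: 27 aroyl enone 3-{4-[(tert-butyldimethylsilyl)oxy]-3-methoxybenzoyl}-4-methoxy-8,8-dimethyl-7-(3-methylbut-2-en-1-yl)-5-Lav-bicyclo[3.3.1]non-3-ene-2,9-dione
Conditions: LiTMP, THF, −78 °C; then 13, −78 °C
Reagents that add atoms: none
Why: vinylic lithiation at C3 of the β-methoxy enone followed by C-acylation with the acid chloride; the hindered bridgehead C1–H should be slower to deprotonate, and no stereocentre is formed.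

Step 19
Reactants: 27 aroyl enone; 4 prenyl bromide
Product: 28 protected target 3-{4-[(tert-butyldimethylsilyl)oxy]-3-methoxybenzoyl}-4-methoxy-8,8-dimethyl-1,7-bis(3-methylbut-2-en-1-yl)-5-Lav-bicyclo[3.3.1]non-3-ene-2,9-dione
Conditions: LDA, THF, −78 °C; then 4, −78 to −20 °C
Reagents that add atoms: none
Why: bridgehead lithiation and alkylation; C1–H is acidified by the C2 and C9 carbonyls but cannot enolise (Bredt), so a pyramidal bridgehead carbanion should form and be alkylated by SN2 on prenyl bromide with retention, the only possible outcome at a bridgehead.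

Step 20
Reactants: 28 protected target
Product: 29 (1R,5R,7R)-4-hydroxy-3-(4-hydroxy-3-methoxybenzoyl)-8,8-dimethyl-1,7-bis(3-methylbut-2-en-1-yl)-5-[(2S)-5-methyl-2-(prop-1-en-2-yl)hex-4-en-1-yl]bicyclo[3.3.1]non-3-ene-2,9-dione
Conditions: LiOH, 1,4-dioxane–H2O, 90 °C; then 0.1 M HCl to pH 4 at 0 °C
Reagents that add atoms: lithium hydroxide, [Li+].[OH-]
Why: hydrolysis of the vinylogous methyl ester by addition–elimination of hydroxide at C4, with cleavage of the aryl silyl ether by the same base; no stereocentre is touched, and the cold, weakly acidic work-up should avoid cyclisation of the enol onto the isopropenyl group.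

**Compound list**

1 | (R)-4-benzyl-1,3-oxazolidin-2-one | O=C1N[C@H](Cc2ccccc2)CO1 | starting material
2 | senecioyl chloride (3-methylbut-2-enoyl chloride) | CC(C)=CC(=O)Cl | starting material
3 | (R)-4-benzyl-3-(3-methylbut-2-enoyl)-1,3-oxazolidin-2-one | CC(C)=CC(=O)N1[C@H](Cc2ccccc2)COC1=O | intermediate
4 | prenyl bromide (1-bromo-3-methylbut-2-ene) | CC(C)=CCBr | starting material
5 | (R)-4-benzyl-3-[(2R)-5-methyl-2-(prop-1-en-2-yl)hex-4-enoyl]-1,3-oxazolidin-2-one | C=C(C)[C@@H](CC=C(C)C)C(=O)N1[C@H](Cc2ccccc2)COC1=O | intermediate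
6 | (R)-lavandulol [(2R)-5-methyl-2-(prop-1-en-2-yl)hex-4-en-1-ol] | OC[C@H](CC=C(C)C)C(C)=C | intermediate
7 | (R)-lavandulyl iodide [(3R)-3-(iodomethyl)-2,6-dimethylhepta-1,5-diene] | IC[C@H](CC=C(C)C)C(C)=C | intermediate
8 | prenol (3-methylbut-2-en-1-ol) | CC(C)=CCO | starting material
9 | [(2S)-3,3-dimethyloxiran-2-yl]methanol | OC[C@@H]1OC1(C)C | intermediate
10 | (2R)-2-(bromomethyl)-3,3-dimethyloxirane | BrC[C@@H]1OC1(C)C | intermediate
11 | vanillic acid (4-hydroxy-3-methoxybenzoic acid) | COc1cc(C(=O)O)ccc1O | starting material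
12 | tert-butyldimethylsilyl 4-[(tert-butyldimethylsilyl)oxy]-3-methoxybenzoate | COc1cc(C(=O)O[Si](C)(C)C(C)(C)C)ccc1O[Si](C)(C)C(C)(C)C | intermediate
13 | 4-[(tert-butyldimethylsilyl)oxy]-3-methoxybenzoyl chloride | COc1cc(C(=O)Cl)ccc1O[Si](C)(C)C(C)(C)C | intermediate
14 | 1,5-dimethoxycyclohexa-1,4-diene | COC1=CCC=C(OC)C1 | starting material
15 | 6-Lav-1,5-dimethoxycyclohexa-1,4-diene | COC1=CCC=C(OC)C1C[C@H](CC=C(C)C)C(C)=C | intermediate
16 | 6-{[(2S)-3,3-dimethyloxiran-2-yl]methyl}-6-Lav-1,5-dimethoxycyclohexa-1,4-diene | COC1=CCC=C(OC)C1(C[C@H](CC=C(C)C)C(C)=C)C[C@@H]2OC2(C)C | intermediate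
17 | C9 methyl oxocarbenium triflate (C1–C8 bond formed; C7–OSiMe3 exo) | C=C(C)[C@@H](CC=C(C)C)C[C@@]12C[C@H](O[Si](C)(C)C)C(C)(C)[C@@H](CC=C1OC)C2=[O+]C.[O-]S(=O)(=O)C(F)(F)F | intermediate
18 | (7S)-7,9-epoxy-4,9-dimethoxy-8,8-dimethyl-5-Lav-bicyclo[3.3.1]non-3-ene (bridgeheads as in 29) | C=C(C)[C@@H](CC=C(C)C)C[C@@]12C[C@H]3C(C)(C)[C@@H](CC=C1OC)[C@]2(OC)O3 | intermediate
19 | (7S)-7,9-epoxy-4,9-dimethoxy-8,8-dimethyl-5-Lav-bicyclo[3.3.1]non-3-en-2-one | C=C(C)[C@@H](CC=C(C)C)C[C@@]12C[C@H]3C(C)(C)[C@@H](C(=O)C=C1OC)[C@]2(OC)O3 | intermediate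
20 | (7S)-7-hydroxy-4-methoxy-8,8-dimethyl-5-Lav-bicyclo[3.3.1]non-3-ene-2,9-dione (OH exo) | C=C(C)[C@@H](CC=C(C)C)C[C@@]12C[C@H](O)C(C)(C)[C@@H](C(=O)C=C1OC)C2=O | intermediate
21 | 4-methoxy-8,8-dimethyl-5-Lav-bicyclo[3.3.1]non-3-ene-2,7,9-trione | C=C(C)[C@@H](CC=C(C)C)C[C@@]12CC(=O)C(C)(C)[C@@H](C(=O)C=C1OC)C2=O | intermediate
22 | N-tert-butyl aldimine of enal 23 | C=C(C)[C@@H](CC=C(C)C)C[C@@]12C/C(=C\C=NC(C)(C)C)C(C)(C)[C@@H](C(=O)C=C1OC)C2=O | intermediate
23 | (E)-2-(4-methoxy-8,8-dimethyl-2,9-dioxo-5-Lav-bicyclo[3.3.1]non-3-en-7-ylidene)acetaldehyde | C=C(C)[C@@H](CC=C(C)C)C[C@@]12C/C(=C\C=O)C(C)(C)[C@@H](C(=O)C=C1OC)C2=O | intermediate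
24 | dimethylphenylsilyl enol ether of aldehyde 25 (chain on C7 endo) | C=C(C)[C@@H](CC=C(C)C)C[C@@]12C[C@@H](C=CO[Si](C)(C)c3ccccc3)C(C)(C)[C@@H](C(=O)C=C1OC)C2=O | intermediate
25 | 2-(4-methoxy-8,8-dimethyl-2,9-dioxo-5-Lav-bicyclo[3.3.1]non-3-en-7-yl)acetaldehyde (chain endo) | C=C(C)[C@@H](CC=C(C)C)C[C@@]12C[C@@H](CC=O)C(C)(C)[C@@H](C(=O)C=C1OC)C2=O | intermediate
26 | 4-methoxy-8,8-dimethyl-7-(3-methylbut-2-en-1-yl)-5-Lav-bicyclo[3.3.1]non-3-ene-2,9-dione (7R; prenyl endo) | C=C(C)[C@@H](CC=C(C)C)C[C@@]12C[C@@H](CC=C(C)C)C(C)(C)[C@@H](C(=O)C=C1OC)C2=O | intermediate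
27 | 3-{4-[(tert-butyldimethylsilyl)oxy]-3-methoxybenzoyl} derivative of 26 | C=C(C)[C@@H](CC=C(C)C)C[C@@]12C[C@@H](CC=C(C)C)C(C)(C)[C@@H](C(=O)C(C(=O)c3ccc(O[Si](C)(C)C(C)(C)C)c(OC)c3)=C1OC)C2=O | intermediate
28 | 1-(3-methylbut-2-en-1-yl) derivative of 27 (4-O-methyl 4'-O-silyl ether of 29) | C=C(C)[C@@H](CC=C(C)C)C[C@@]12C[C@@H](CC=C(C)C)C(C)(C)[C@@](CC=C(C)C)(C(=O)C(C(=O)c3ccc(O[Si](C)(C)C(C)(C)C)c(OC)c3)=C1OC)C2=O | intermediate
29 | (1R,5R,7R)-4-hydroxy-3-(4-hydroxy-3-methoxybenzoyl)-8,8-dimethyl-1,7-bis(3-methylbut-2-en-1-yl)-5-[(2S)-5-methyl-2-(prop-1-en-2-yl)hex-4-en-1-yl]bicyclo[3.3.1]non-3-ene-2,9-dione | C=C(C)[C@@H](CC=C(C)C)C[C@@]12C[C@@H](CC=C(C)C)C(C)(C)[C@@](CC=C(C)C)(C(=O)C(C(=O)c3ccc(O)c(OC)c3)=C1O)C2=O | target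

**Totals**

Total step count: 20. Longest linear sequence: 16 steps (steps 1–4, then 9–20).

**Steps most likely to fail, with fallbacks**

1. Step 19 (bridgehead prenylation). The bridgehead next to C8 may be deprotonated slowly, the proton may return before alkylation, or prenyl bromide may be attacked in the SN2′ sense, so that little C1–C bond is formed. The fallback sets out from 27. The bridgehead anion is trapped with iodine, the smallest electrophile (LDA, then I2), to give the C1 iodide F1. Iodine–magnesium exchange (i-PrMgCl·LiCl, −78 °C) followed by copper-catalysed coupling with allyl bromide should give the C1-allyl compound F2. Cross-metathesis with 2-methyl-2-butene (Grubbs second-generation catalyst) turns allyl into prenyl and comes back to the route at 28.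

2. Step 12 (allylic oxidation). Hydrogen abstraction may also occur at the allylic positions of the lavandulyl chain, or oxidation may go further, so that site selectivity is lost. The fallback avoids C–H abstraction and sets out from 18. Aqueous HCl hydrolyses both the enol ether and the ketal to the hydroxy diketone F3. IBX (DMSO, 70 °C) oxidises the C7 alcohol and dehydrogenates the C4 ketone, the only carbonyl that can form an unstrained enone, to the enone F4. Nucleophilic epoxidation (t-BuOOH, DBU) gives the epoxy ketone F5. Palladium(0)-catalysed isomerisation of the α,β-epoxy ketone gives the cyclic 1,3-diketone F6. O-Methylation (Me3SiCHN2) then gives 21; the 2-methoxy regioisomer would be separated and recycled by hydrolysis. The route is rejoined at 21, so steps 13 and 14 fall away.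

3. Step 15 (formyl olefination). The lithiated imine may add to the C9 carbonyl or to the enone, or may simply enolise the C7 ketone. The fallback uses that enolisation instead and sets out from 21. Only the C7 ketone can enolise (C9 has bridgehead neighbours), so KHMDS/PhNTf2 should give the C6=C7 enol triflate F7. Stille coupling with (Z)-tributyl(2-ethoxyvinyl)stannane (Pd(PPh3)4, LiCl) gives the dienyl ether F8. Dilute aqueous acid hydrolyses the enol ether and brings the double bond into conjugation, which comes back to the route at 23.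

**Further compounds**

F1 | step 19 | C1 bridgehead iodide of 27 | C=C(C)[C@@H](CC=C(C)C)C[C@@]12C[C@@H](CC=C(C)C)C(C)(C)[C@@](I)(C(=O)C(C(=O)c3ccc(O[Si](C)(C)C(C)(C)C)c(OC)c3)=C1OC)C2=O
F2 | step 19 | C1-allyl analogue of 28 | C=C(C)[C@@H](CC=C(C)C)C[C@@]12C[C@@H](CC=C(C)C)C(C)(C)[C@@](CC=C)(C(=O)C(C(=O)c3ccc(O[Si](C)(C)C(C)(C)C)c(OC)c3)=C1OC)C2=O
F3 | step 12 | (7S)-7-hydroxy-8,8-dimethyl-5-Lav-bicyclo[3.3.1]nonane-4,9-dione | C=C(C)[C@@H](CC=C(C)C)C[C@@]12C[C@H](O)C(C)(C)[C@@H](CCC1=O)C2=O
F4 | step 12 | 8,8-dimethyl-5-Lav-bicyclo[3.3.1]non-2-ene-4,7,9-trione | C=C(C)[C@@H](CC=C(C)C)C[C@@]12CC(=O)C(C)(C)[C@@H](C=CC1=O)C2=O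
F5 | step 12 | 2,3-epoxide of F4 (epoxide face immaterial) | C=C(C)[C@@H](CC=C(C)C)C[C@@]12CC(=O)C(C)(C)[C@@H](C3OC3C1=O)C2=O
F6 | step 12 | 4-hydroxy-8,8-dimethyl-5-Lav-bicyclo[3.3.1]non-3-ene-2,7,9-trione (enol of the 2,4-dione) | C=C(C)[C@@H](CC=C(C)C)C[C@@]12CC(=O)C(C)(C)[C@@H](C(=O)C=C1O)C2=O
F7 | step 15 | C6=C7 enol triflate of 21 | C=C(C)[C@@H](CC=C(C)C)C[C@@]12C=C(OS(=O)(=O)C(F)(F)F)C(C)(C)[C@@H](C(=O)C=C1OC)C2=O
F8 | step 15 | 7-[(Z)-2-ethoxyvinyl] C6=C7 diene derived from F7 | C=C(C)[C@@H](CC=C(C)C)C[C@@]12C=C(/C=C\OCC)C(C)(C)[C@@H](C(=O)C=C1OC)C2=O
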